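**Plan**
- The retrosynthesis first cuts the two depside ester C(=O)–O bonds: ring A carbonyl to O4 of ring B, and ring B carbonyl to O4 of ring C. This gives two benzyl-protected orsellinic-type acids and methyl orsellinate as ring C.
- Ring C is then cut at C1–CO2Me and C6–CH3. The ester carbon on C1 and the methyl carbon on C6 are neighbours and O2 flanks C1, so ring C maps onto a C1≡C6 aryne polarised by that oxygen, which takes both carbons from dimethyl malonate.
- Forward: ortho-silylaryl triflate (3 steps), aryne insertion into a malonate C–C bond, selective saponification, Barton decarboxylation of the arylacetic acid to the C6 methyl, hydrogenolysis to ring C.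
- Rings A and B come from 2,4-dihydroxy-6-methylbenzaldehyde by selective O-alkylation and Pinnick oxidation; ring B is esterified onto ring C and debenzylated, then ring A is esterified onto ring B and debenzylated.
- No ring is formed (all three benzene rings are bought) and the target has no stereocentre, so no stereocontrol is needed.

Key step: step 4

Assumption: 3,5-bis(benzyloxy)phenol (1), dimethyl malonate (7) and 2,4-dihydroxy-6-methylbenzaldehyde (15) are taken as commercial; compound 14 is methyl orsellinate, itself purchasable, so steps 14–17 can be rehearsed on bought material.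

**Route**

Step 1
Reactants: 1 3,5-bis(benzyloxy)phenol
Product: 2 3,5-bis(benzyloxy)-2-bromophenol
Conditions: NBS, CH2Cl2, −78 °C to rt
Reagents that add atoms: N-bromosuccinimide, O=C1CCC(=O)N1Br
Why: Electrophilic aromatic bromination with NBS in a non-polar solvent at low temperature should go ortho to the free hydroxyl (C2 and C6 are equivalent), the hydrogen-bonded phenol delivering bromine in preference to C4 between the two benzyloxy groups.

Step 2
Reactants: 2 3,5-bis(benzyloxy)-2-bromophenol
Product: 3 [3,5-bis(benzyloxy)-2-bromophenoxy]trimethylsilane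
Conditions: HMDS, THF, 70 °C; concentrate
Reagents that add atoms: hexamethyldisilazane, C[Si](C)(C)N[Si](C)(C)C
Why: O-silylation of the phenol with HMDS gives the aryl trimethylsilyl ether with ammonia as the only by-product, so the crude ether can be used after evaporation.

Step 3
Reactants: 3 [3,5-bis(benzyloxy)-2-bromophenoxy]trimethylsilane
Product: 6 3,5-bis(benzyloxy)-2-(trimethylsilyl)phenyl trifluoromethanesulfonate, via aryllithium 4 (not isolated), via lithium 2-silylphenoxide 5 (not isolated)
Conditions: n-BuLi, THF, −100 to −80 °C; Tf2O, −100 to −78 °C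
Reagents that add atoms: trifluoromethanesulfonic anhydride, O=S(=O)(OS(=O)(=O)C(F)(F)F)C(F)(F)F
Why: Bromine–lithium exchange at −100 °C, faster than metalation of the benzylic ether positions, gives aryllithium 4, which undergoes the 1,3 O→C silyl shift (retro-Brook rearrangement) to phenoxide 5, and O-triflation of 5 completes the ortho-silylaryl triflate.

Step 4
Reactants: 6 3,5-bis(benzyloxy)-2-(trimethylsilyl)phenyl trifluoromethanesulfonate; 7 dimethyl malonate
Product: 10 methyl 2,4-bis(benzyloxy)-6-(2-methoxy-2-oxoethyl)benzoate, via 3,5-bis(benzyloxy)benzyne 8 (not isolated), via potassium benzocyclobutenoxide 9 (not isolated)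
Conditions: KF, 18-crown-6, 7 (2 equiv), THF, rt
Reagents that add atoms: none
Why: Fluoride removes the trimethylsilyl group of 6 with loss of triflate to give aryne 8, and the potassium enolate of 7 adds to the aryne carbon remote from the flanking benzyloxy group (the former C–OTf carbon), which places the aryl anion ortho to that oxygen. This anion closes onto one ester carbonyl of the malonate arm (4-exo-trig) to give benzocyclobutenoxide 9, whose strained ring opens by retro-aldol-type cleavage to the ester-stabilised benzylic enolate, and proton transfer from 7 gives 10 and passes the enolate on. The reaction is the known insertion of arynes into the C–C sigma bond of malonates and beta-keto esters (aryne acyl-alkylation), which includes 3,5-dialkoxyarynes. The four-membered ring is transient, no ring is kept and no stereocentre is formed. The step needs regioselective addition to the unsymmetrical aryne, secured by the inductively withdrawing benzyloxy group beside the triple bond, which stabilises negative charge at its ortho carbon and distorts the aryne so that the remote carbon is the more electrophilic; it also needs ring closure to outrun protonation of the aryl anion, which the aprotic medium and the nearby ester carbonyl favour.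

Step 5
Reactants: 10 methyl 2,4-bis(benzyloxy)-6-(2-methoxy-2-oxoethyl)benzoate
Product: 11 2-[3,5-bis(benzyloxy)-2-(methoxycarbonyl)phenyl]acetic acid
Conditions: LiOH·H2O (1.2 equiv), THF/H2O, 0 °C to rt; 1 M HCl
Reagents that add atoms: lithium hydroxide, [Li+].[OH-]
Why: Saponification (BAc2) with a slight excess of LiOH should touch only the unhindered aliphatic ester, since the aryl ester is flanked by two ortho substituents and shielded from addition of hydroxide.

Step 6
Reactants: 11 2-[3,5-bis(benzyloxy)-2-(methoxycarbonyl)phenyl]acetic acid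
Product: 13 methyl 2,4-bis(benzyloxy)-6-methylbenzoate, via Barton ester 12 (not isolated)
Conditions: N-hydroxypyridine-2-thione, DCC, DMAP (cat.), CH2Cl2, 0 °C to rt, dark; then t-BuSH, hν (tungsten lamp), rt
Reagents that add atoms: none
Why: Barton reductive decarboxylation, in which thiohydroxamate ester 12 fragments under visible light in a radical chain to CO2 and the benzylic radical, which takes hydrogen from t-BuSH to give the aryl methyl group while the thiyl radical carries the chain.

Step 7
Reactants: 13 methyl 2,4-bis(benzyloxy)-6-methylbenzoate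
Product: 14 methyl 2,4-dihydroxy-6-methylbenzoate (methyl orsellinate, ring C)
Conditions: H2 (1 atm), Pd/C, EtOAc/MeOH, rt
Reagents that add atoms: none
Why: Catalytic hydrogenolysis over Pd/C cleaves both aryl benzyl ethers and leaves the methyl ester and the arene untouched.

Step 8
Reactants: 15 2,4-dihydroxy-6-methylbenzaldehyde
Product: 16 4-(benzyloxy)-2-hydroxy-6-methylbenzaldehyde
Conditions: BnBr (1.0 equiv), K2CO3, acetone, reflux
Reagents that add atoms: benzyl bromide, BrCc1ccccc1
Why: Williamson etherification with one equivalent of BnBr should be selective for the 4-hydroxyl, because the 2-hydroxyl is hydrogen-bonded to the formyl oxygen and is less acidic and less nucleophilic.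

Step 9
Reactants: 16 4-(benzyloxy)-2-hydroxy-6-methylbenzaldehyde
Product: 17 4-(benzyloxy)-2-methoxy-6-methylbenzaldehyde
Conditions: MeI (excess), K2CO3, DMF, 50 °C
Reagents that add atoms: iodomethane, CI
Why: Williamson methylation of the remaining chelated phenol needs the more forcing DMF conditions but has no competing site.

Step 10
Reactants: 17 4-(benzyloxy)-2-methoxy-6-methylbenzaldehyde
Product: 18 4-(benzyloxy)-2-methoxy-6-methylbenzoic acid (ring B acid)
Conditions: NaClO2, NaH2PO4, 2-methyl-2-butene, t-BuOH/THF/H2O, rt
Reagents that add atoms: sodium chlorite, [Na+].[O-]Cl=O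
Why: Pinnick oxidation converts the hindered, electron-rich aldehyde to the acid under buffered conditions without touching the benzyl ether, 2-methyl-2-butene removing the hypochlorous acid that would otherwise chlorinate the ring.

Step 11
Reactants: 15 2,4-dihydroxy-6-methylbenzaldehyde
Product: 19 2-hydroxy-4-methoxy-6-methylbenzaldehyde
Conditions: MeI (1.0 equiv), K2CO3, acetone, reflux
Reagents that add atoms: iodomethane, CI
Why: Williamson methylation with one equivalent of MeI should go to the unchelated 4-hydroxyl for the same reason as in step 8.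

Step 12
Reactants: 19 2-hydroxy-4-methoxy-6-methylbenzaldehyde
Product: 20 2-(benzyloxy)-4-methoxy-6-methylbenzaldehyde
Conditions: BnBr, K2CO3, DMF, 60 °C
Reagents that add atoms: benzyl bromide, BrCc1ccccc1
Why: Williamson benzylation of the chelated 2-hydroxyl under DMF conditions protects it for the later esterification.

Step 13
Reactants: 20 2-(benzyloxy)-4-methoxy-6-methylbenzaldehyde
Product: 21 2-(benzyloxy)-4-methoxy-6-methylbenzoic acid (ring A acid)
Conditions: NaClO2, NaH2PO4, 2-methyl-2-butene, t-BuOH/THF/H2O, rt
Reagents that add atoms: sodium chlorite, [Na+].[O-]Cl=O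
Why: Pinnick oxidation as in step 10, the benzyl and methyl ethers being inert to buffered chlorite.

Step 14
Reactants: 14 methyl 2,4-dihydroxy-6-methylbenzoate; 18 4-(benzyloxy)-2-methoxy-6-methylbenzoic acid
Product: 23 3-hydroxy-4-(methoxycarbonyl)-5-methylphenyl 4-(benzyloxy)-2-methoxy-6-methylbenzoate, via mixed trifluoroacetic anhydride 22 (not isolated)
Conditions: (CF3CO)2O, toluene, rt; aq. NaHCO3 work-up
Reagents that add atoms: none
Why: Esterification through mixed anhydride 22, which ionises readily to the acylium ion of the electron-rich 2,6-disubstituted acid and so overcomes its hindrance (the established way to depside esters), should acylate the free 4-hydroxyl of 14 and not the 2-hydroxyl, which is hydrogen-bonded to the ester carbonyl.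

Step 15
Reactants: 23 3-hydroxy-4-(methoxycarbonyl)-5-methylphenyl 4-(benzyloxy)-2-methoxy-6-methylbenzoate
Product: 24 3-hydroxy-4-(methoxycarbonyl)-5-methylphenyl 4-hydroxy-2-methoxy-6-methylbenzoate
Conditions: H2 (1 atm), Pd/C, EtOAc, rt
Reagents that add atoms: none
Why: Catalytic hydrogenolysis removes the aryl benzyl ether, and the aryl ester linkage is stable to H2 over Pd/C.

Step 16
Reactants: 24 3-hydroxy-4-(methoxycarbonyl)-5-methylphenyl 4-hydroxy-2-methoxy-6-methylbenzoate; 21 2-(benzyloxy)-4-methoxy-6-methylbenzoic acid
Product: 26 4-{[3-hydroxy-4-(methoxycarbonyl)-5-methylphenoxy]carbonyl}-3-methoxy-5-methylphenyl 2-(benzyloxy)-4-methoxy-6-methylbenzoate, via mixed trifluoroacetic anhydride 25 (not isolated)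
Conditions: (CF3CO)2O, toluene, rt; aq. NaHCO3 work-up
Reagents that add atoms: none
Why: The same mixed-anhydride esterification as in step 14 should acylate the ring B hydroxyl, the only unchelated phenol of 24, the ring C hydroxyl being tied up by its hydrogen bond to the methyl ester.

Step 17
Reactants: 26 4-{[3-hydroxy-4-(methoxycarbonyl)-5-methylphenoxy]carbonyl}-3-methoxy-5-methylphenyl 2-(benzyloxy)-4-methoxy-6-methylbenzoate
Product: 27 4-{[3-hydroxy-4-(methoxycarbonyl)-5-methylphenoxy]carbonyl}-3-methoxy-5-methylphenyl 2-hydroxy-4-methoxy-6-methylbenzoate (CNP0357736.0)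
Conditions: H2 (1 atm), Pd/C, EtOAc, rt
Reagents that add atoms: none
Why: Catalytic hydrogenolysis of the last benzyl ether frees the ring A hydroxyl while both depside esters and the methyl ester stay intact.

**Compound list**

1 | 3,5-bis(benzyloxy)phenol | Oc1cc(OCc2ccccc2)cc(OCc2ccccc2)c1 | starting material
2 | 3,5-bis(benzyloxy)-2-bromophenol | Oc1cc(OCc2ccccc2)cc(OCc2ccccc2)c1Br | intermediate
3 | [3,5-bis(benzyloxy)-2-bromophenoxy]trimethylsilane | C[Si](C)(C)Oc1cc(OCc2ccccc2)cc(OCc2ccccc2)c1Br | intermediate
4 | {2,4-bis(benzyloxy)-6-[(trimethylsilyl)oxy]phenyl}lithium | [Li]c1c(O[Si](C)(C)C)cc(OCc2ccccc2)cc1OCc1ccccc1 | intermediate (not isolated)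
5 | lithium 3,5-bis(benzyloxy)-2-(trimethylsilyl)phenoxide | [Li+].[O-]c1cc(OCc2ccccc2)cc(OCc2ccccc2)c1[Si](C)(C)C | intermediate (not isolated)
6 | 3,5-bis(benzyloxy)-2-(trimethylsilyl)phenyl trifluoromethanesulfonate | C[Si](C)(C)c1c(OCc2ccccc2)cc(OCc2ccccc2)cc1OS(=O)(=O)C(F)(F)F | intermediate
7 | dimethyl malonate | COC(=O)CC(=O)OC | starting material
8 | 3,5-bis(benzyloxy)benzyne (1,2-didehydro-3,5-bis(benzyloxy)benzene) | C1(OCc2ccccc2)=CC(OCc2ccccc2)=CC#C1 | intermediate (not isolated)
9 | potassium 3,5-bis(benzyloxy)-7-methoxy-8-(methoxycarbonyl)bicyclo[4.2.0]octa-1,3,5-trien-7-olate (benzocyclobutenoxide, transient, diastereomers not defined) | [K+].[O-]C1(OC)C(C(=O)OC)c2cc(OCc3ccccc3)cc(OCc3ccccc3)c21 | intermediate (not isolated)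
10 | methyl 2,4-bis(benzyloxy)-6-(2-methoxy-2-oxoethyl)benzoate | COC(=O)Cc1cc(OCc2ccccc2)cc(OCc2ccccc2)c1C(=O)OC | intermediate
11 | 2-[3,5-bis(benzyloxy)-2-(methoxycarbonyl)phenyl]acetic acid | OC(=O)Cc1cc(OCc2ccccc2)cc(OCc2ccccc2)c1C(=O)OC | intermediate
12 | 2-thioxopyridin-1(2H)-yl 2-[3,5-bis(benzyloxy)-2-(methoxycarbonyl)phenyl]acetate (Barton ester) | COC(=O)c1c(CC(=O)ON2C=CC=CC2=S)cc(OCc2ccccc2)cc1OCc1ccccc1 | intermediate (not isolated)
13 | methyl 2,4-bis(benzyloxy)-6-methylbenzoate | COC(=O)c1c(C)cc(OCc2ccccc2)cc1OCc1ccccc1 | intermediate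
14 | methyl 2,4-dihydroxy-6-methylbenzoate (methyl orsellinate) | COC(=O)c1c(C)cc(O)cc1O | intermediate
15 | 2,4-dihydroxy-6-methylbenzaldehyde | Cc1cc(O)cc(O)c1C=O | starting material
16 | 4-(benzyloxy)-2-hydroxy-6-methylbenzaldehyde | Cc1cc(OCc2ccccc2)cc(O)c1C=O | intermediate
17 | 4-(benzyloxy)-2-methoxy-6-methylbenzaldehyde | COc1cc(OCc2ccccc2)cc(C)c1C=O | intermediate
18 | 4-(benzyloxy)-2-methoxy-6-methylbenzoic acid | COc1cc(OCc2ccccc2)cc(C)c1C(=O)O | intermediate
19 | 2-hydroxy-4-methoxy-6-methylbenzaldehyde | COc1cc(C)c(C=O)c(O)c1 | intermediate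
20 | 2-(benzyloxy)-4-methoxy-6-methylbenzaldehyde | COc1cc(C)c(C=O)c(OCc2ccccc2)c1 | intermediate
21 | 2-(benzyloxy)-4-methoxy-6-methylbenzoic acid | COc1cc(C)c(C(=O)O)c(OCc2ccccc2)c1 | intermediate
22 | 4-(benzyloxy)-2-methoxy-6-methylbenzoic trifluoroacetic anhydride | COc1cc(OCc2ccccc2)cc(C)c1C(=O)OC(=O)C(F)(F)F | intermediate (not isolated)
23 | 3-hydroxy-4-(methoxycarbonyl)-5-methylphenyl 4-(benzyloxy)-2-methoxy-6-methylbenzoate | COC(=O)c1c(C)cc(OC(=O)c2c(C)cc(OCc3ccccc3)cc2OC)cc1O | intermediate
24 | 3-hydroxy-4-(methoxycarbonyl)-5-methylphenyl 4-hydroxy-2-methoxy-6-methylbenzoate | COC(=O)c1c(C)cc(OC(=O)c2c(C)cc(O)cc2OC)cc1O | intermediate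
25 | 2-(benzyloxy)-4-methoxy-6-methylbenzoic trifluoroacetic anhydride | COc1cc(C)c(C(=O)OC(=O)C(F)(F)F)c(OCc2ccccc2)c1 | intermediate (not isolated)
26 | 4-{[3-hydroxy-4-(methoxycarbonyl)-5-methylphenoxy]carbonyl}-3-methoxy-5-methylphenyl 2-(benzyloxy)-4-methoxy-6-methylbenzoate | COC(=O)c1c(C)cc(OC(=O)c2c(C)cc(OC(=O)c3c(C)cc(OC)cc3OCc3ccccc3)cc2OC)cc1O | intermediate
27 | 4-{[3-hydroxy-4-(methoxycarbonyl)-5-methylphenoxy]carbonyl}-3-methoxy-5-methylphenyl 2-hydroxy-4-methoxy-6-methylbenzoate (CNP0357736.0) | COC(=O)c1c(C)cc(OC(=O)c2c(C)cc(OC(=O)c3c(C)cc(OC)cc3O)cc2OC)cc1O | target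

**Step count and risks**

Total step count: 17. Longest linear sequence: 11 steps (steps 1–7, then 14–17).

Steps most likely to fail:

Step 4. The aryl anion may be protonated by the malonate before the 4-exo closure, so that plain C-arylation of the malonate competes with insertion, or the product enolate may capture a second aryne. Fallback: setting out from 6, the same aryne 8 is generated with CsF in MeCN in the presence of 1,1-dimethoxyethene and taken in a [2+2] cycloaddition. The same polarisation sends the nucleophilic CH2 terminus to the remote aryne carbon and should give the benzocyclobutenone acetal 2,4-bis(benzyloxy)-8,8-dimethoxybicyclo[4.2.0]octa-1,3,5-triene F1. Mild acid hydrolysis (aq. HCl, THF) should give the ketone 3,5-bis(benzyloxy)bicyclo[4.2.0]octa-1,3,5-trien-7-one F2. NaOMe in MeOH should then add to the carbonyl and open the four-membered ring at the C(=O)–CH2 bond, the benzylic carbanion being protonated to the methyl group. This forms the same two skeletal bonds on the same aryne and comes back to the route at 13, so that steps 5 and 6 are not needed.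

Step 6. The light- and heat-sensitive thiohydroxamate ester may decay outside the chain, and the stabilised benzylic radical may recombine at sulfur to a benzyl pyridyl sulfide in place of taking hydrogen from the thiol. Fallback: setting out from 11, esterification with N-hydroxyphthalimide (N,N'-diisopropylcarbodiimide, cat. DMAP, CH2Cl2) should give the isolable redox-active ester 1,3-dioxoisoindolin-2-yl 2-[3,5-bis(benzyloxy)-2-(methoxycarbonyl)phenyl]acetate F3. Nickel-catalysed reductive decarboxylation of F3 with a silane as hydrogen source (NiCl2·6H2O, 4,7-diphenyl-1,10-phenanthroline, Zn, PhSiH3, THF/DMF/i-PrOH, 40 °C) should deliver the methyl compound, and the route is rejoined at 13.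

Step 16. Esterification of the hindered acid at a phenol that already sits on a diaryl ester may be sluggish, and during a long exposure to trifluoroacetic acid the depside link in place can exchange acyl groups or the chelated ring C hydroxyl can begin to compete. Fallback: rings A and B are joined first at the aldehyde stage, where the phenol partner is small, has one hydroxyl and no aryl ester. Setting out from 17, hydrogenolysis (H2, Pd/C, EtOAc, stopped after one equivalent so that the formyl group is kept) should give 4-hydroxy-2-methoxy-6-methylbenzaldehyde F4. Acylation of F4 with acid 21 through its mixed anhydride 25 ((CF3CO)2O, toluene) should give 4-formyl-3-methoxy-5-methylphenyl 2-(benzyloxy)-4-methoxy-6-methylbenzoate F5. Pinnick oxidation, which needs no hydrolysis and so spares the aryl ester, should give the acid 4-{[2-(benzyloxy)-4-methoxy-6-methylbenzoyl]oxy}-2-methoxy-6-methylbenzoic acid F6. F6 is then activated as 4-{[2-(benzyloxy)-4-methoxy-6-methylbenzoyl]oxy}-2-methoxy-6-methylbenzoic trifluoroacetic anhydride F7 and esterified with the 4-hydroxyl of 14 under the conditions of step 14. This path comes back to the route at 26 and leaves steps 14 and 15 aside.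

Further compounds
F1 | step 4 | 2,4-bis(benzyloxy)-8,8-dimethoxybicyclo[4.2.0]octa-1,3,5-triene | COC1(OC)Cc2cc(OCc3ccccc3)cc(OCc3ccccc3)c21
F2 | step 4 | 3,5-bis(benzyloxy)bicyclo[4.2.0]octa-1,3,5-trien-7-one | O=C1Cc2cc(OCc3ccccc3)cc(OCc3ccccc3)c21
F3 | step 6 | 1,3-dioxoisoindolin-2-yl 2-[3,5-bis(benzyloxy)-2-(methoxycarbonyl)phenyl]acetate | COC(=O)c1c(CC(=O)ON2C(=O)c3ccccc3C2=O)cc(OCc2ccccc2)cc1OCc1ccccc1
F4 | step 16 | 4-hydroxy-2-methoxy-6-methylbenzaldehyde | COc1cc(O)cc(C)c1C=O
F5 | step 16 | 4-formyl-3-methoxy-5-methylphenyl 2-(benzyloxy)-4-methoxy-6-methylbenzoate | COc1cc(C)c(C(=O)Oc2cc(C)c(C=O)c(OC)c2)c(OCc2ccccc2)c1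
F6 | step 16 | 4-{[2-(benzyloxy)-4-methoxy-6-methylbenzoyl]oxy}-2-methoxy-6-methylbenzoic acid | COc1cc(C)c(C(=O)Oc2cc(C)c(C(=O)O)c(OC)c2)c(OCc2ccccc2)c1
F7 | step 16 | 4-{[2-(benzyloxy)-4-methoxy-6-methylbenzoyl]oxy}-2-methoxy-6-methylbenzoic trifluoroacetic anhydride | COc1cc(C)c(C(=O)Oc2cc(C)c(C(=O)OC(=O)C(F)(F)F)c(OC)c2)c(OCc2ccccc2)c1
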